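## Retrosynthetic overview

- The C8 ester is made last (Yamaguchi) from the 8‑hydroxy α‑methylene lactone and (2S,3R)‑2,3‑dimethyloxirane‑2‑carboxylic acid, the latter from tiglyl alcohol by Sharpless epoxidation and oxidation.
- Key disconnection C7–C11: the α‑methylene‑γ‑lactone is annulated onto the finished ten‑membered carbocycle by a tethered epoxide alkylation/Horner–Wadsworth–Emmons cascade of the O6 phosphonoacetate. The enabling feature is that the O6 ester and the oxygen of the cis C7–C8 oxirane lie on opposite faces of the cyclodeca‑1(10),3‑diene ring (threo). The C11 carbanion therefore sits behind the C7–O bond, oxirane strain drives the 5‑exo‑tet closure, inversion at C7 gives the cis‑fused lactone, and O8 is released next to the C9 acetate.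
- The carbocycle is closed by ring‑closing metathesis that forms the Z C3=C4 alkene from an allyl and a methallyl terminus.
- The open chain comes from a Nozaki–Hiyama–Kishi union (C9–C10) of a cis‑epoxy aldehyde with a Z alkenyl iodide; the aldehyde comes from a silyl propargyl ether by formylation, Brown methallylation (C6), Lindlar reduction and hydroxyl‑directed threo epoxidation.
- Ring order: C7–C8 oxirane (step 7), ten‑membered carbocycle (step 13), γ‑lactone (step 14); the side‑chain oxirane is made separately (step 15).

Key step: step 14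

Remark: all intermediates use germacrane‑style locants. Ring carbons are C1–C10 (C6 carries the lactone oxygen, C7 the lactone carbon, C8 the epoxy ester, C9 the acetate, C4 and C10 the methyl groups); C11 is the lactone α‑carbon, C12 the carbonyl, C13 the exocyclic methylene. The side‑chain oxirane of the target has cis methyl groups, (2S,3R), i.e. it is the epoxide of tiglic acid.

## Route

Step 1
Reactants: 1 but-2-yn-1-ol
Product: 3 (Z)-3-iodobut-2-en-1-ol, via cyclic alkenylaluminate 2 (not isolated)
Conditions: NaAlH2(OCH2CH2OCH3)2, THF, 0 °C → rt; then I2, THF, −78 → 0 °C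
Reagents that add atoms: iodine, II
Why: trans-hydroalumination of the propargylic alkoxide (hydride to C2, aluminium held at C3 by the oxygen) followed by iodinolysis with retention gives the Z alkenyl iodide, a standard hydroalumination–iodination of propargylic alcohols.

Step 2
Reactants: 3 (Z)-3-iodobut-2-en-1-ol
Product: 4 (Z)-1-bromo-3-iodobut-2-ene
Conditions: PBr3, Et2O, 0 °C
Reagents that add atoms: phosphorus tribromide, BrP(Br)Br
Why: SN2-type bromination of the primary allylic alcohol at low temperature leaves the alkenyl iodide and the alkene geometry untouched.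

Step 3
Reactants: 4 (Z)-1-bromo-3-iodobut-2-ene
Product: 5 (Z)-5-iodohexa-1,4-diene
Conditions: CH2=CHMgBr, CuI (10 mol %), THF, −40 → 0 °C
Reagents that add atoms: vinylmagnesium bromide, C=C[Mg]Br
Why: copper-catalysed Grignard allylic substitution is forced to the primary carbon because the other allyl terminus is the fully substituted iodine-bearing carbon, so the Z iodoalkene is carried through unchanged.

Step 4
Reactants: 6 tert-butyldimethyl(prop-2-yn-1-yloxy)silane
Product: 8 4-[(tert-butyldimethylsilyl)oxy]but-2-ynal, via lithium acetylide 7 (not isolated)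
Conditions: n-BuLi, THF, −78 °C; DMF, −78 → 0 °C; poured into aq. KH2PO4
Reagents that add atoms: N,N-dimethylformamide, CN(C)C=O
Why: formylation of the lithium acetylide with DMF, with a reverse quench into phosphate buffer so that the liberated amine does not add to the ynal.

Step 5
Reactants: 8 4-[(tert-butyldimethylsilyl)oxy]but-2-ynal
Product: 10 (4S)-1-[(tert-butyldimethylsilyl)oxy]-6-methylhept-6-en-2-yn-4-ol, via diisopinocampheylborinate 9 (not isolated)
Conditions: (−)-Ipc2BOMe, CH2=C(CH3)CH2MgCl, Et2O, −78 °C → rt; then 8, −78 °C; NaOH, H2O2, 0 °C → rt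
Reagents that add atoms: 2-methylallylmagnesium chloride, CC(=C)C[Mg]Cl
Why: Brown asymmetric allylboration, in which the (+)-α-pinene-derived methallylborane adds to the Si face of the ynal through a chair transition state and sets C6 as S.

Step 6
Reactants: 10 (4S)-1-[(tert-butyldimethylsilyl)oxy]-6-methylhept-6-en-2-yn-4-ol
Product: 11 (2Z,4S)-1-[(tert-butyldimethylsilyl)oxy]-6-methylhepta-2,6-dien-4-ol
Conditions: H2 (1 atm), Pd/CaCO3 poisoned with Pb(OAc)2, quinoline, EtOAc, rt
Reagents that add atoms: none
Why: Lindlar semihydrogenation delivers H2 syn to give the Z C7=C8 alkene, and the 1,1-disubstituted alkene is reduced far more slowly than the alkyne.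

Step 7
Reactants: 11 (2Z,4S)-1-[(tert-butyldimethylsilyl)oxy]-6-methylhepta-2,6-dien-4-ol
Product: 12 (1S)-1-[(2R,3S)-3-{[(tert-butyldimethylsilyl)oxy]methyl}oxiran-2-yl]-3-methylbut-3-en-1-ol
Conditions: Ti(OiPr)4 (0.3 equiv), t-BuOOH, 4 Å MS, CH2Cl2, −20 °C
Reagents that add atoms: tert-butyl hydroperoxide, CC(C)(C)OO
Why: hydroxyl-directed epoxidation by the titanium alkoxide/alkyl peroxide (the tartrate-free form of the Sharpless reagent) touches only the allylic alkene, and in this Z allylic alcohol 1,3-allylic strain holds H6 in the alkene plane so that oxygen is delivered syn to the bound hydroxyl, which should give the threo (6S,7R,8S) epoxy alcohol with a cis oxirane.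

Step 8
Reactants: 12 (1S)-1-[(2R,3S)-3-{[(tert-butyldimethylsilyl)oxy]methyl}oxiran-2-yl]-3-methylbut-3-en-1-ol; 13 (diethoxyphosphoryl)acetic acid
Product: 14 (1S)-1-[(2R,3S)-3-{[(tert-butyldimethylsilyl)oxy]methyl}oxiran-2-yl]-3-methylbut-3-en-1-yl (diethoxyphosphoryl)acetate
Conditions: EDC·HCl, DMAP (cat.), CH2Cl2, 0 °C → rt
Reagents that add atoms: none
Why: Steglich-type carbodiimide/DMAP esterification installs the tether of the key step and at the same time masks O6, so that the later C9 aldehyde cannot close to a lactol.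

Step 9
Reactants: 14 (1S)-1-[(2R,3S)-3-{[(tert-butyldimethylsilyl)oxy]methyl}oxiran-2-yl]-3-methylbut-3-en-1-yl (diethoxyphosphoryl)acetate
Product: 15 (1S)-1-[(2R,3S)-3-(hydroxymethyl)oxiran-2-yl]-3-methylbut-3-en-1-yl (diethoxyphosphoryl)acetate
Conditions: HF·pyridine, pyridine, THF, 0 °C → rt
Reagents that add atoms: none
Why: fluoride cleavage of the primary silyl ether under buffered, non-basic conditions, which neither deprotonate the phosphonoacetate nor open the oxirane.

Step 10
Reactants: 15 (1S)-1-[(2R,3S)-3-(hydroxymethyl)oxiran-2-yl]-3-methylbut-3-en-1-yl (diethoxyphosphoryl)acetate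
Product: 16 (1S)-1-[(2R,3R)-3-formyloxiran-2-yl]-3-methylbut-3-en-1-yl (diethoxyphosphoryl)acetate
Conditions: Dess–Martin periodinane, pyridine, CH2Cl2, 0 °C → rt
Reagents that add atoms: none
Why: Dess–Martin oxidation gives the cis-epoxy aldehyde under near-neutral conditions, and the oxirane carbon next to the carbonyl cannot epimerise.

Step 11
Reactants: 16 (1S)-1-[(2R,3R)-3-formyloxiran-2-yl]-3-methylbut-3-en-1-yl (diethoxyphosphoryl)acetate; 5 (Z)-5-iodohexa-1,4-diene
Product: 18 (1S)-1-{(2R,3S)-3-[(1S,2Z)-1-hydroxy-2-methylhexa-2,5-dien-1-yl]oxiran-2-yl}-3-methylbut-3-en-1-yl (diethoxyphosphoryl)acetate, via alkenylchromium dichloride 17 (not isolated)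
Conditions: CrCl2 (excess), NiCl2 (2 mol %), DMSO, rt
Reagents that add atoms: none
Why: Nozaki–Hiyama–Kishi coupling, in which the alkenylchromium species is formed with retention of the Z geometry and adds only to the aldehyde, and Felkin–Anh attack anti to the C8–O bond of the cis-epoxy aldehyde should set C9 as S (erythro epoxy alcohol).

Step 12
Reactants: 18 (1S)-1-{(2R,3S)-3-[(1S,2Z)-1-hydroxy-2-methylhexa-2,5-dien-1-yl]oxiran-2-yl}-3-methylbut-3-en-1-yl (diethoxyphosphoryl)acetate
Product: 19 (1S)-1-{(2R,3S)-3-[(1S,2Z)-1-acetoxy-2-methylhexa-2,5-dien-1-yl]oxiran-2-yl}-3-methylbut-3-en-1-yl (diethoxyphosphoryl)acetate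
Conditions: Ac2O, pyridine, DMAP (cat.), CH2Cl2, 0 °C → rt
Reagents that add atoms: acetic anhydride, CC(=O)OC(C)=O
Why: DMAP-catalysed acetylation of the secondary allylic alcohol installs the C9 acetate of the target under conditions too weakly basic to deprotonate the phosphonoacetate.

Step 13
Reactants: 19 (1S)-1-{(2R,3S)-3-[(1S,2Z)-1-acetoxy-2-methylhexa-2,5-dien-1-yl]oxiran-2-yl}-3-methylbut-3-en-1-yl (diethoxyphosphoryl)acetate
Product: 20 (6S,7R,8S,9S)-9-acetoxy-7,8-epoxy-4,10-dimethylcyclodeca-1(10),3-dien-6-yl (diethoxyphosphoryl)acetate (both ring alkenes Z)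
Conditions: second-generation Grubbs catalyst RuCl2(H2IMes)(PCy3)(=CHPh) (10 mol %), 1,4-benzoquinone, toluene (1 mM), 80 °C
Reagents that add atoms: none
Why: ring-closing metathesis between the monosubstituted and the 1,1-disubstituted terminal alkenes closes the ten-membered ring with loss of ethene; the cis oxirane and the Z C1=C10 alkene pre-organise the chain, no smaller ring is available to the carbene, and the skipped diene in a ten-membered ring should accept only the Z C3=C4 alkene.

Step 14
Reactants: 20 (6S,7R,8S,9S)-9-acetoxy-7,8-epoxy-4,10-dimethylcyclodeca-1(10),3-dien-6-yl (diethoxyphosphoryl)acetate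
Product: 22 (6S,7R,8R,9S)-9-acetoxy-8-hydroxy-4,10-dimethyl-1(10)Z,3Z-cyclodecadiene carrying the cis-fused α-methylene-γ-lactone (O6–C12, C11–C7), via α-phosphono lactone 21 (not isolated)
Conditions: NaH (1.05 equiv), THF, 0 → 45 °C; then (CH2O)n, 0 °C → rt; aq. NH4Cl
Reagents that add atoms: formaldehyde (as paraformaldehyde), C=O
Why: Proposed new method: NaH removes only a phosphonoacetate proton (far more acidic than the acetate), and the carbanion, held by the O6 tether on the ring face opposite to the oxirane oxygen, attacks C7 from behind the C7–O bond in a 5-exo-tet closure of the γ-lactone driven by release of oxirane strain; the closest known reaction types are the telescoped intramolecular Michael/olefination of O-tethered phosphonoacetates (same tether, carbanion and lactone closure, with an enone in place of the oxirane), the 5-exo epoxide alkylations of epoxynitrile anions, and the opening of epoxides by phosphonoacetate anions in the Wadsworth–Emmons cyclopropanation. C7 is set by SN2 inversion, so the (7R,8S) oxirane configuration alone dictates the cis-fused lactone, and C8 keeps its oxygen with retention as the free hydroxyl needed for the last step. The alkoxide first formed should be protonated at once by the much more acidic α-phosphono lactone C–H, which gives carbanion 21 and suppresses acetyl migration from O9, translactonisation to O8 and the phosphoryl transfer that leads to cyclopropanes. Paraformaldehyde then triggers the Horner–Wadsworth–Emmons olefination, which installs the exocyclic methylene and removes the activating group in the same flask. The selectivity needed is attack at C7 and not C8 (5-exo versus 6-endo), secured by the three-atom tether and the collinear trajectory, and reaction at the oxirane and not at an alkene, secured by the polar mechanism.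

Step 15
Reactants: 23 (E)-2-methylbut-2-en-1-ol
Product: 24 [(2R,3R)-2,3-dimethyloxiran-2-yl]methanol
Conditions: Ti(OiPr)4 (5 mol %), D-(−)-diethyl tartrate (6 mol %), t-BuOOH, 4 Å MS, CH2Cl2, −20 °C
Reagents that add atoms: tert-butyl hydroperoxide, CC(C)(C)OO
Why: Sharpless asymmetric epoxidation, in which the D-(−)-tartrate catalyst delivers oxygen to the face of the E allylic alcohol that gives the (2R,3R) epoxy alcohol, setting both oxirane centres.

Step 16
Reactants: 24 [(2R,3R)-2,3-dimethyloxiran-2-yl]methanol
Product: 25 (2S,3R)-2,3-dimethyloxirane-2-carboxylic acid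
Conditions: TEMPO (cat.), PhI(OAc)2, MeCN/H2O, rt
Reagents that add atoms: water, O
Why: TEMPO-catalysed oxidation takes the primary alcohol through the aldehyde hydrate to the acid without touching the oxirane (the descriptor at C2 changes only because the substituent priorities change).

Step 17
Reactants: 22 the 8-hydroxy α-methylene lactone; 25 (2S,3R)-2,3-dimethyloxirane-2-carboxylic acid
Product: 26 CNP0188864.1, (6S,7S,8R,9S)-9-acetoxy-8-[(2S,3R)-2,3-dimethyloxirane-2-carbonyloxy] α-methylene lactone
Conditions: 2,4,6-trichlorobenzoyl chloride, Et3N, toluene, rt; then 22, DMAP, rt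
Reagents that add atoms: none
Why: Yamaguchi esterification through the mixed anhydride acylates the hindered C8 hydroxyl without touching any stereocentre, and the acid has no α-hydrogen and cannot epimerise.

## Compound list

1 | but-2-yn-1-ol | CC#CCO | starting material
2 | cyclic alkenylaluminate (sodium salt; Al bonded to O and to C3 of the butenyl unit, two 2-methoxyethoxy ligands) | CC1=CCO[Al-]1(OCCOC)OCCOC.[Na+] | intermediate (not isolated)
3 | (Z)-3-iodobut-2-en-1-ol | OC/C=C(/C)I | intermediate
4 | (Z)-1-bromo-3-iodobut-2-ene | BrC/C=C(/C)I | intermediate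
5 | (Z)-5-iodohexa-1,4-diene | C=CC/C=C(/C)I | intermediate
6 | tert-butyldimethyl(prop-2-yn-1-yloxy)silane | C#CCO[Si](C)(C)C(C)(C)C | starting material
7 | lithium acetylide of 6 | [Li]C#CCO[Si](C)(C)C(C)(C)C | intermediate (not isolated)
8 | 4-[(tert-butyldimethylsilyl)oxy]but-2-ynal | O=CC#CCO[Si](C)(C)C(C)(C)C | intermediate
9 | diisopinocampheylborinate of 10 (O6–B(Ipc)2, Ipc groups from (+)-α-pinene) | CC(=C)C[C@H](OB([C@@H]1C[C@@H]2C[C@@H](C2(C)C)[C@H]1C)[C@@H]1C[C@@H]2C[C@@H](C2(C)C)[C@H]1C)C#CCO[Si](C)(C)C(C)(C)C | intermediate (not isolated)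
10 | (4S)-1-[(tert-butyldimethylsilyl)oxy]-6-methylhept-6-en-2-yn-4-ol (C6 S) | CC(=C)C[C@H](O)C#CCO[Si](C)(C)C(C)(C)C | intermediate
11 | (2Z,4S)-1-[(tert-butyldimethylsilyl)oxy]-6-methylhepta-2,6-dien-4-ol | CC(=C)C[C@H](O)/C=C\CO[Si](C)(C)C(C)(C)C | intermediate
12 | (1S)-1-[(2R,3S)-3-{[(tert-butyldimethylsilyl)oxy]methyl}oxiran-2-yl]-3-methylbut-3-en-1-ol (threo, cis oxirane; 6S,7R,8S) | CC(=C)C[C@H](O)[C@H]1O[C@H]1CO[Si](C)(C)C(C)(C)C | intermediate
13 | (diethoxyphosphoryl)acetic acid | OC(=O)CP(=O)(OCC)OCC | starting material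
14 | (1S)-1-[(2R,3S)-3-{[(tert-butyldimethylsilyl)oxy]methyl}oxiran-2-yl]-3-methylbut-3-en-1-yl (diethoxyphosphoryl)acetate | CC(=C)C[C@H](OC(=O)CP(=O)(OCC)OCC)[C@H]1O[C@H]1CO[Si](C)(C)C(C)(C)C | intermediate
15 | (1S)-1-[(2R,3S)-3-(hydroxymethyl)oxiran-2-yl]-3-methylbut-3-en-1-yl (diethoxyphosphoryl)acetate | CC(=C)C[C@H](OC(=O)CP(=O)(OCC)OCC)[C@H]1O[C@H]1CO | intermediate
16 | (1S)-1-[(2R,3R)-3-formyloxiran-2-yl]-3-methylbut-3-en-1-yl (diethoxyphosphoryl)acetate | CC(=C)C[C@H](OC(=O)CP(=O)(OCC)OCC)[C@H]1O[C@H]1C=O | intermediate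
17 | [(2Z)-hexa-2,5-dien-2-yl]chromium dichloride | C=CC/C=C(/C)[Cr](Cl)Cl | intermediate (not isolated)
18 | (1S)-1-{(2R,3S)-3-[(1S,2Z)-1-hydroxy-2-methylhexa-2,5-dien-1-yl]oxiran-2-yl}-3-methylbut-3-en-1-yl (diethoxyphosphoryl)acetate (6S,7R,8S,9S) | CC(=C)C[C@H](OC(=O)CP(=O)(OCC)OCC)[C@H]1O[C@H]1[C@@H](O)/C(C)=C\CC=C | intermediate
19 | (1S)-1-{(2R,3S)-3-[(1S,2Z)-1-acetoxy-2-methylhexa-2,5-dien-1-yl]oxiran-2-yl}-3-methylbut-3-en-1-yl (diethoxyphosphoryl)acetate | CC(=C)C[C@H](OC(=O)CP(=O)(OCC)OCC)[C@H]1O[C@H]1[C@@H](OC(C)=O)/C(C)=C\CC=C | intermediate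
20 | (6S,7R,8S,9S)-9-acetoxy-7,8-epoxy-4,10-dimethylcyclodeca-1(10),3-dien-6-yl (diethoxyphosphoryl)acetate, both ring alkenes Z | O=C(CP(=O)(OCC)OCC)O[C@H]1C/C(C)=C\C/C=C(/C)[C@H](OC(C)=O)[C@@H]2O[C@H]12 | intermediate
21 | cis-fused α-(diethoxyphosphoryl)-γ-lactone of the ring (O6–C12, C11–C7), 8-OH free, 9-OAc, C11 epimers, present as its sodium derivative | CCOP(=O)(OCC)C1C(=O)O[C@H]2C/C(C)=C\C/C=C(/C)[C@H](OC(C)=O)[C@H](O)[C@@H]12 | intermediate (not isolated)
22 | (6S,7R,8R,9S)-9-acetoxy-8-hydroxy-4,10-dimethyl-1(10)Z,3Z-cyclodecadiene with cis-fused α-methylene-γ-lactone (O6–C12, C11–C7) | C=C1C(=O)O[C@H]2C/C(C)=C\C/C=C(/C)[C@H](OC(C)=O)[C@H](O)[C@@H]12 | intermediate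
23 | (E)-2-methylbut-2-en-1-ol | C/C=C(\C)CO | starting material
24 | [(2R,3R)-2,3-dimethyloxiran-2-yl]methanol | OC[C@@]1(C)O[C@@H]1C | intermediate
25 | (2S,3R)-2,3-dimethyloxirane-2-carboxylic acid | OC(=O)[C@@]1(C)O[C@@H]1C | intermediate
26 | CNP0188864.1: (6S,7S,8R,9S)-9-acetoxy-8-[(2S,3R)-2,3-dimethyloxirane-2-carbonyloxy]-4,10-dimethyl-1(10)Z,3Z-cyclodecadiene with cis-fused α-methylene-γ-lactone | C=C1C(=O)O[C@H]2C/C(C)=C\C/C=C(/C)[C@H](OC(C)=O)[C@H](OC(=O)[C@@]3(C)O[C@@H]3C)[C@@H]12 | target

## Step count and risks

Total steps: 17. Longest linear sequence: 12 (steps 4–14 and 17).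

Steps most likely to fail:

1. Step 14 (proposed new method). The stabilised carbanion may be too weak a nucleophile or may not reach the reactive ester rotamer, so that the oxirane is not opened. Alternatively the transient C8 alkoxide may cause acetyl migration or translactonisation before proton transfer. The fallback sets out from 20 and returns at 22. The phosphonoacetate is first converted by Horner–Wadsworth–Emmons methylenation under Masamune–Roush conditions (LiCl, DBU, (CH2O)n, MeCN) into the macrocyclic epoxy acrylate F1. The ring is then closed with PMe3 in t-BuOH by a phosphine-mediated Morita–Baylis–Hillman alkylation, in which the β-phosphonio enolate attacks C7 of the oxirane and loss of the phosphine regenerates the methylene group. The first operation is routine; the second is a known ring closure for enone/epoxide pairs but is an extension to an acrylate ester, so it is the weaker part of this fallback. It gives 22 directly, with the same inversion at C7.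

2. Step 13. The strained ten-membered ring with a trisubstituted alkene may not close, giving oligomers instead, or ruthenium hydrides may shift the terminal 1,4-diene into conjugation. The fallback changes the order of ring formation; it sets out from 19 and returns at 22. The tethered epoxide alkylation is run first without the olefination (NaH, THF, 0 → 45 °C, AcOH quench) to give the open-chain α-phosphono lactone F2. Its cis-fused five-membered ring holds the two alkene-bearing arms on one face. Ring-closing metathesis of F2 under the conditions of step 13 then gives 21, here isolated, and K2CO3 with aqueous formaldehyde converts 21 into 22.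

3. Step 11. Facial selectivity at C9 may be poor in the addition to the epoxy aldehyde, and the oxirane may be partly opened by chromium salts. The fallback sets the centre by reduction instead of addition; it sets out from 18 (as the C9 epimer mixture) and returns at 18. Dess–Martin oxidation gives the epoxy enone F3, and Zn(BH4)2 in Et2O at −20 °C reduces it under chelation control of the α,β-epoxy ketone to the erythro (9S) epoxy alcohol 18.

Further compounds
F1 | step 14 | (6S,7R,8S,9S)-9-acetoxy-7,8-epoxy-4,10-dimethylcyclodeca-1(10),3-dien-6-yl acrylate, both ring alkenes Z | C=CC(=O)O[C@H]1C/C(C)=C\C/C=C(/C)[C@H](OC(C)=O)[C@@H]2O[C@H]12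
F2 | step 13 | open-chain cis-4,5-disubstituted α-(diethoxyphosphoryl)-γ-butyrolactone: C6 bears the 2-methylallyl group, C7 bears the (1R,2S,3Z)-2-acetoxy-1-hydroxy-3-methylhepta-3,6-dienyl chain | CCOP(=O)(OCC)C1C(=O)O[C@@H](CC(C)=C)[C@H]1[C@@H](O)[C@@H](OC(C)=O)/C(C)=C\CC=C
F3 | step 11 | (1S)-3-methyl-1-{(2R,3R)-3-[(2Z)-2-methylhexa-2,5-dienoyl]oxiran-2-yl}but-3-en-1-yl (diethoxyphosphoryl)acetate | CC(=C)C[C@H](OC(=O)CP(=O)(OCC)OCC)[C@H]1O[C@H]1C(=O)/C(C)=C\CC=C
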